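**Retrosynthetic overview**

- Last ring-forming event: the aryl C–O(acyl) bond of the dibenzo[b,e][1,4]dioxepin-11-one (ester O10 to C9a of ring B, the carbon ortho to the diaryl-ether oxygen) is closed from a bromo seco diacid by photosensitised nickel C–O coupling. Acid in the same flask then folds the hydroxy keto acid of ring B into the spiroketal lactone.
- Enabling feature: in the seco diacid the CO2H of ring A and the C–Br carbon of ring B are both ortho to the same diaryl-ether oxygen, so the carboxylate oxygen sits six atoms from that carbon. The ether carbon of ring B has no ortho or para acceptor (no Smiles scrambling), and ring B carries CO2H, benzylic C=O and the (R)-carbinol in the 1,5/1,5 array that collapses to the spiro[isochromanone-3,2'-oxane].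
- The C–Br comes from the NH2 of 4-amino-5-chloro-2-methoxybenzoic acid: NH2 → NO2 turns the neighbouring C–Cl into an SNAr site for the ring A phenol (diaryl ether), then NO2 → NH2 → Br.
- The keto acid of ring A travels as a 3-pentylisocoumarin (toluate-anion acylation). The side chain of ring B is attached by carboxylate-directed C–H acylmethylation with a sulfoxonium ylide made from (R)-δ-hexanolactone, itself from (R)-propylene oxide.
- Ring order: chiral δ-lactone → isocoumarin (ring A) → diaryl ether → spiroketal isochromanone (ring B, reopened by hydroxide) → dioxepinone, oxane and δ-lactone together in the key step.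

Key step: step 12

Remark: the (S) spiro centre next to (R)-CHCH3 is the anomerically stabilised spiroketal with equatorial methyl, so it is assumed to form under equilibrating acid; methyl 2-hydroxy-4-methoxy-6-methylbenzoate and 4-amino-5-chloro-2-methoxybenzoic acid are taken as purchasable.

**Route**

Step 1
Reactants: 1 ethyl propiolate; 2 (R)-propylene oxide
Product: 3 ethyl (5R)-5-hydroxyhex-2-ynoate
Conditions: n-BuLi, THF, −78 °C; BF3·OEt2; 2, −78 °C; then aq. HCl
Reagents that add atoms: none
Why: Yamaguchi–Hirao alkynylation, in which the lithium acetylide opens the BF3-activated epoxide by SN2 attack at the unsubstituted carbon, so the (R) carbinol centre of 2 is carried into 3 unchanged.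

Step 2
Reactants: 3 ethyl (5R)-5-hydroxyhex-2-ynoate
Product: 5 (6R)-6-methyloxan-2-one, via hydroxy ester 4 (not isolated)
Conditions: H2 (1 atm), 10% Pd/C, EtOAc, 25 °C; then TsOH·H2O (cat.), CH2Cl2, 25 °C
Reagents that add atoms: none
Why: Heterogeneous hydrogenation saturates the alkyne and acid-catalysed lactonisation (6-exo-trig) of the δ-hydroxy ester closes the oxanone without touching the stereocentre.

Step 3
Reactants: 5 (6R)-6-methyloxan-2-one; 6 trimethylsulfoxonium iodide
Product: 7 (6R)-1-[dimethyl(oxo)-λ6-sulfanylidene]-6-hydroxyheptan-2-one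
Conditions: 6, KOtBu, THF, 65 °C; then 5, 0 → 25 °C
Reagents that add atoms: none
Why: Corey–Chaykovsky-type C-acylation of dimethylsulfoxonium methylide by the lactone should open the ring and, after proton transfer, give the stabilised β-keto sulfoxonium ylide with the free (R)-carbinol.

Step 4
Reactants: 8 methyl 2-hydroxy-4-methoxy-6-methylbenzoate; 9 methyl hexanoate
Product: 11 8-hydroxy-6-methoxy-3-pentyl-1H-isochromen-1-one, via keto ester 10 (not isolated)
Conditions: LiN(i-Pr)2 (LDA, 3.2 equiv), THF, −78 °C; 9, −78 → 0 °C; AcOH; then TsOH·H2O (cat.), toluene, 90 °C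
Reagents that add atoms: none
Why: Lateral lithiation of the ortho-toluate (phenoxide–benzylic dianion) and Claisen-type acylation by the ester should give the 2-oxoheptyl ketone, which acid-catalysed enol lactonisation ties to the ester as the isocoumarin.

Step 5
Reactants: 12 4-amino-5-chloro-2-methoxybenzoic acid
Product: 13 5-chloro-2-methoxy-4-nitrobenzoic acid
Conditions: mCPBA (4 equiv), ClCH2CH2Cl, 70 °C
Reagents that add atoms: mCPBA (3-chloroperoxybenzoic acid), O=C(OO)c1cccc(Cl)c1
Why: Peracid oxidation of the weakly basic aniline (through hydroxylamine and nitroso stages) should give the nitroarene, whose nitro group stands ortho to chlorine.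

Step 6
Reactants: 11 8-hydroxy-6-methoxy-3-pentyl-1H-isochromen-1-one; 13 5-chloro-2-methoxy-4-nitrobenzoic acid
Product: 14 2-methoxy-5-[(6-methoxy-1-oxo-3-pentyl-1H-isochromen-8-yl)oxy]-4-nitrobenzoic acid
Conditions: K2CO3 (3 equiv), DMSO, 110 °C; then aq. HCl
Reagents that add atoms: none
Why: SNAr (addition–elimination) of the phenoxide of 11 at the chlorine ortho to the nitro group, which stabilises the Meisenheimer adduct, while the nitro group para to the carboxylate is not activated for displacement.

Step 7
Reactants: 14 2-methoxy-5-[(6-methoxy-1-oxo-3-pentyl-1H-isochromen-8-yl)oxy]-4-nitrobenzoic acid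
Product: 15 4-amino-2-methoxy-5-[(6-methoxy-1-oxo-3-pentyl-1H-isochromen-8-yl)oxy]benzoic acid
Conditions: H2 (1 atm), 5% Pt/C (sulfided), EtOAc, 25 °C
Reagents that add atoms: none
Why: Chemoselective catalytic hydrogenation of the nitro group over sulfided platinum should leave the enol-lactone C=C and the diaryl ether untouched.

Step 8
Reactants: 15 4-amino-2-methoxy-5-[(6-methoxy-1-oxo-3-pentyl-1H-isochromen-8-yl)oxy]benzoic acid
Product: 17 4-bromo-2-methoxy-5-[(6-methoxy-1-oxo-3-pentyl-1H-isochromen-8-yl)oxy]benzoic acid, via arenediazonium bromide 16 (not isolated)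
Conditions: NaNO2, 48% aq. HBr (excess), MeCN, 0 °C; then CuBr (20 mol%), 60 °C
Reagents that add atoms: hydrogen bromide, Br
Why: Sandmeyer reaction, in which diazotisation and copper-mediated bromide transfer place bromine on the carbon that will later carry the ester oxygen.

Step 9
Reactants: 17 4-bromo-2-methoxy-5-[(6-methoxy-1-oxo-3-pentyl-1H-isochromen-8-yl)oxy]benzoic acid; 7 (6R)-1-[dimethyl(oxo)-λ6-sulfanylidene]-6-hydroxyheptan-2-one
Product: 19 (3S,6'R)-6-bromo-8-methoxy-5-[(6-methoxy-1-oxo-3-pentyl-1H-isochromen-8-yl)oxy]-6'-methylspiro[isochromane-3,2'-oxan]-1-one, via hydroxy keto acid 18 (not isolated)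
Conditions: [Cp*RhCl2]2 (5 mol%), AgSbF6 (20 mol%), NaOAc (30 mol%), (CF3)2CHOH, 60 °C; then TsOH·H2O (10 mol%), CH2Cl2, 25 °C
Reagents that add atoms: none
Why: Carboxylate-directed C–H acylmethylation, in which the Cp* complex of trivalent rhodium metalates the only free ortho position and the carbene from the sulfoxonium ylide inserts (loss of DMSO), should give 18, and acid-catalysed spiroketal lactonisation then sets the spiro centre as (S) under thermodynamic control by the (R)-carbinol (equatorial methyl, axial acyloxy C–O bond, anomeric effect), any enol lactone formed from 18 converging on the same ketal.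

Step 10
Reactants: 19 (3S,6'R)-6-bromo-8-methoxy-5-[(6-methoxy-1-oxo-3-pentyl-1H-isochromen-8-yl)oxy]-6'-methylspiro[isochromane-3,2'-oxan]-1-one
Product: 20 (3S,6'R)-6-bromo-8-hydroxy-5-[(6-methoxy-1-oxo-3-pentyl-1H-isochromen-8-yl)oxy]-6'-methylspiro[isochromane-3,2'-oxan]-1-one
Conditions: BCl3 (3 equiv), CH2Cl2, −78 → 0 °C; then H2O
Reagents that add atoms: none
Why: Chelation-assisted BCl3 demethylation should cleave only the methyl ether peri to the lactone carbonyl, leaving the non-chelated methoxy group of ring A and the diaryl ether intact.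

Step 11
Reactants: 20 (3S,6'R)-6-bromo-8-hydroxy-5-[(6-methoxy-1-oxo-3-pentyl-1H-isochromen-8-yl)oxy]-6'-methylspiro[isochromane-3,2'-oxan]-1-one
Product: 21 2-{6-bromo-3-carboxy-4-hydroxy-2-[(6R)-6-hydroxy-2-oxoheptyl]phenoxy}-4-methoxy-6-(2-oxoheptyl)benzoic acid
Conditions: LiOH (8 equiv), THF/H2O (3:1), 25 °C; then 1 M HCl to pH 4, 0 °C
Reagents that add atoms: water, O
Why: Saponification opens the enol lactone of ring A (isocoumarin to keto acid) and the acyl-ketal lactone of ring B, and cold acidification returns the two free acids, whose ring–chain tautomers all converge in step 12.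

Step 12
Reactants: 21 2-{6-bromo-3-carboxy-4-hydroxy-2-[(6R)-6-hydroxy-2-oxoheptyl]phenoxy}-4-methoxy-6-(2-oxoheptyl)benzoic acid
Product: 23 target CNP0301127.1 [(3S,6'R)-spiroketal-lactone depsidone], via ring-B-open depsidone acid 22 (not isolated)
Conditions: NiBr2·glyme (10 mol%), 4,4'-di-tert-butyl-2,2'-bipyridine (10 mol%), Ir(ppy)3 (2 mol%), t-BuNH(i-Pr) (2.1 equiv), DMF (0.01 M), blue LEDs, 25 °C; then 1 M HCl, THF, 0 → 25 °C
Reagents that add atoms: none
Why: Zerovalent nickel inserts into the C–Br bond of ring B, the ring A carboxylate (ortho to the same ether oxygen) displaces bromide to give an eight-membered aryl–nickel carboxylate chelate, and triplet energy transfer from excited Ir(ppy)3 to this divalent nickel complex triggers C(aryl)–O(acyl) reductive elimination, which closes the seven-membered 1,4-dioxepinone by contraction of the nickelacycle. The closest known reaction type is the photosensitised nickel-catalysed esterification of aryl bromides with carboxylic acids, with Ullmann-type lactonisation of 2'-halobiaryl-2-carboxylic acids as its thermal analogue. On acidification the hydroxy keto acid of 22 collapses: the (R)-carbinol adds to the ketone (6-exo-trig hemiketalisation, oxane ring) and the carboxylic acid captures the derived cyclic oxocarbenium ion (6-exo-trig, δ-lactone ring). The new spiro centre is set under thermodynamic control by the (R)-methyl carbinol, the chair oxane with equatorial methyl and axial C–O(acyl) bond (anomeric effect) being the (S) isomer. The step needs the ring A carboxylate rather than the phenol, the alcohol or the ring B carboxylate as the nickel-bound nucleophile (only the two acids are ionised by the hindered amine, the ring B carboxylate is para to C–Br and cannot reach it, and high dilution suppresses intermolecular coupling), no Smiles scrambling (the ether carbon of ring B has no ortho or para acceptor), and survival of the aryl ester beside the enolisable 2-oxoheptyl ketone (room temperature, no excess base, brief dilute acid).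

**Compound list**

1 | ethyl propiolate | C#CC(=O)OCC | starting material
2 | (R)-propylene oxide [(2R)-2-methyloxirane] | C[C@@H]1CO1 | starting material
3 | ethyl (5R)-5-hydroxyhex-2-ynoate | CCOC(=O)C#CC[C@@H](C)O | intermediate
4 | ethyl (5R)-5-hydroxyhexanoate | CCOC(=O)CCC[C@@H](C)O | intermediate
5 | (6R)-6-methyloxan-2-one [(R)-δ-hexanolactone] | C[C@@H]1CCCC(=O)O1 | intermediate
6 | trimethylsulfoxonium iodide | C[S+](C)(C)=O.[I-] | starting material
7 | (6R)-1-[dimethyl(oxo)-λ6-sulfanylidene]-6-hydroxyheptan-2-one | C[C@@H](O)CCCC(=O)C=S(C)(C)=O | intermediate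
8 | methyl 2-hydroxy-4-methoxy-6-methylbenzoate | COC(=O)c1c(C)cc(OC)cc1O | starting material
9 | methyl hexanoate | CCCCCC(=O)OC | starting material
10 | methyl 2-hydroxy-4-methoxy-6-(2-oxoheptyl)benzoate | CCCCCC(=O)Cc1cc(OC)cc(O)c1C(=O)OC | intermediate
11 | 8-hydroxy-6-methoxy-3-pentyl-1H-isochromen-1-one | CCCCCC1=Cc2cc(OC)cc(O)c2C(=O)O1 | intermediate
12 | 4-amino-5-chloro-2-methoxybenzoic acid | COc1cc(N)c(Cl)cc1C(=O)O | starting material
13 | 5-chloro-2-methoxy-4-nitrobenzoic acid | COc1cc([N+](=O)[O-])c(Cl)cc1C(=O)O | intermediate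
14 | 2-methoxy-5-[(6-methoxy-1-oxo-3-pentyl-1H-isochromen-8-yl)oxy]-4-nitrobenzoic acid | CCCCCC1=Cc2cc(OC)cc(Oc3cc(C(=O)O)c(OC)cc3[N+](=O)[O-])c2C(=O)O1 | intermediate
15 | 4-amino-2-methoxy-5-[(6-methoxy-1-oxo-3-pentyl-1H-isochromen-8-yl)oxy]benzoic acid | CCCCCC1=Cc2cc(OC)cc(Oc3cc(C(=O)O)c(OC)cc3N)c2C(=O)O1 | intermediate
16 | 4-carboxy-5-methoxy-2-[(6-methoxy-1-oxo-3-pentyl-1H-isochromen-8-yl)oxy]benzenediazonium bromide | CCCCCC1=Cc2cc(OC)cc(Oc3cc(C(=O)O)c(OC)cc3[N+]#N)c2C(=O)O1.[Br-] | intermediate
17 | 4-bromo-2-methoxy-5-[(6-methoxy-1-oxo-3-pentyl-1H-isochromen-8-yl)oxy]benzoic acid | CCCCCC1=Cc2cc(OC)cc(Oc3cc(C(=O)O)c(OC)cc3Br)c2C(=O)O1 | intermediate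
18 | 4-bromo-2-[(6R)-6-hydroxy-2-oxoheptyl]-6-methoxy-3-[(6-methoxy-1-oxo-3-pentyl-1H-isochromen-8-yl)oxy]benzoic acid | CCCCCC1=Cc2cc(OC)cc(Oc3c(Br)cc(OC)c(C(=O)O)c3CC(=O)CCC[C@@H](C)O)c2C(=O)O1 | intermediate
19 | (3S,6'R)-6-bromo-8-methoxy-5-[(6-methoxy-1-oxo-3-pentyl-1H-isochromen-8-yl)oxy]-6'-methylspiro[isochromane-3,2'-oxan]-1-one | CCCCCC1=Cc2cc(OC)cc(Oc3c(Br)cc(OC)c4c3C[C@]3(CCC[C@@H](C)O3)OC4=O)c2C(=O)O1 | intermediate
20 | (3S,6'R)-6-bromo-8-hydroxy-5-[(6-methoxy-1-oxo-3-pentyl-1H-isochromen-8-yl)oxy]-6'-methylspiro[isochromane-3,2'-oxan]-1-one | CCCCCC1=Cc2cc(OC)cc(Oc3c(Br)cc(O)c4c3C[C@]3(CCC[C@@H](C)O3)OC4=O)c2C(=O)O1 | intermediate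
21 | 2-{6-bromo-3-carboxy-4-hydroxy-2-[(6R)-6-hydroxy-2-oxoheptyl]phenoxy}-4-methoxy-6-(2-oxoheptyl)benzoic acid | CCCCCC(=O)Cc1cc(OC)cc(Oc2c(Br)cc(O)c(C(=O)O)c2CC(=O)CCC[C@@H](C)O)c1C(=O)O | intermediate
22 | 8-hydroxy-6-[(6R)-6-hydroxy-2-oxoheptyl]-3-methoxy-11-oxo-1-(2-oxoheptyl)-11H-dibenzo[b,e][1,4]dioxepine-7-carboxylic acid | CCCCCC(=O)Cc1cc(OC)cc2c1C(=O)Oc1cc(O)c(C(=O)O)c(CC(=O)CCC[C@@H](C)O)c1O2 | intermediate
23 | target CNP0301127.1: depsidone with 2-oxoheptyl and methoxy on ring A, hydroxy on ring B, and ring B fused to the (3S,6'R)-6'-methylspiro[δ-lactone-oxane] ketal | CCCCCC(=O)Cc1cc(OC)cc2c1C(=O)Oc1cc(O)c3c(c1O2)C[C@]1(CCC[C@@H](C)O1)OC3=O | target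

**Step count**

Total step count: 12. Longest linear sequence: 8 steps (steps 5, 6, 7, 8, 9, 10, 11, 12, from 12 to 23).

**Three steps most likely to fail**

Step 12, the key step. What may go wrong is slow C–O reductive elimination at an aryl–nickel centre that carries an ortho aryloxy group and sits on an electron-rich ring, so that hydrodebromination or intermolecular esterification by the second carboxylate competes. During the acidic finish the new aryl ester may also transfer its acyl group to the enol of the neighbouring ketone. The fallback sets out from 21 and closes ring B first. Treatment with 2 M HCl in THF at 25 °C should give the ring-closed bromo keto acid F1, in which the only free carboxylic acid is that of ring A. Miyaura borylation with palladium diacetate, XPhos, B2pin2 and KOAc in dioxane at 80 °C should then give the pinacol boronate F2. Chan–Lam–Evans coupling of the arylboron with the carboxylic acid, using copper diacetate, pyridine and 4 Å molecular sieves under air in CH2Cl2 at 25 °C, forms the same C–O bond oxidatively with no acid afterwards and comes back to the route at 23.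

Step 9. What may go wrong is sluggish C–H metalation at a position wedged between the carboxyl group and the bulky aryloxy group, and insertion of the metal carbenoid into the free O–H groups instead. The fallback sets out from 13 and 7 and does the annulation before the fragments are joined. The rhodium conditions of step 9 applied to the small acid, whose C–H is flanked only by CO2H and Cl, should give the chloro nitro hydroxy keto acid F3 and, after TsOH in CH2Cl2, the chloro nitro spiroketal lactone F4. SNAr with 11 using K2CO3 in DMSO at 110 °C, chloride ortho to nitro leaving in preference to the nitro group, should give the nitro diaryl ether F5. Hydrogenation over sulfided Pt/C should give the aniline F6, and NaNO2 with HBr followed by CuBr should give the diazonium bromide F7, which loses dinitrogen and comes back to the route at 19.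

Step 4. What may go wrong is incomplete benzylic deprotonation once the phenoxide is formed, and self-condensation of the toluate anion with the ester group in place of acylation by 9. The fallback sets out from 8 and removes the acidic phenol first. MeI and K2CO3 in acetone should give methyl 2,4-dimethoxy-6-methylbenzoate F8. Lithium diisopropylamide and 9 in THF at −78 °C should give the dimethoxy keto ester F9, and TsOH in toluene at 90 °C should close it to 6,8-dimethoxy-3-pentyl-1H-isochromen-1-one F10. BCl3 in CH2Cl2 at −78 → 0 °C cleaves only the methyl ether peri to the lactone carbonyl and comes back to the route at 11.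

**Further compounds**

F1 | step 12 | 2-{[(3S,6'R)-6-bromo-8-hydroxy-6'-methyl-1-oxospiro[isochromane-3,2'-oxan]-5-yl]oxy}-4-methoxy-6-(2-oxoheptyl)benzoic acid | CCCCCC(=O)Cc1cc(OC)cc(Oc2c(Br)cc(O)c3c2C[C@]2(CCC[C@@H](C)O2)OC3=O)c1C(=O)O
F2 | step 12 | 2-{[(3S,6'R)-8-hydroxy-6'-methyl-1-oxo-6-(4,4,5,5-tetramethyl-1,3,2-dioxaborolan-2-yl)spiro[isochromane-3,2'-oxan]-5-yl]oxy}-4-methoxy-6-(2-oxoheptyl)benzoic acid | CCCCCC(=O)Cc1cc(OC)cc(Oc2c(B3OC(C)(C)C(C)(C)O3)cc(O)c3c2C[C@]2(CCC[C@@H](C)O2)OC3=O)c1C(=O)O
F3 | step 9 | 3-chloro-2-[(6R)-6-hydroxy-2-oxoheptyl]-6-methoxy-4-nitrobenzoic acid | COc1cc([N+](=O)[O-])c(Cl)c(CC(=O)CCC[C@@H](C)O)c1C(=O)O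
F4 | step 9 | (3S,6'R)-5-chloro-8-methoxy-6'-methyl-6-nitrospiro[isochromane-3,2'-oxan]-1-one | Clc1c([N+](=O)[O-])cc(OC)c2c1C[C@]1(CCC[C@@H](C)O1)OC2=O
F5 | step 9 | (3S,6'R)-8-methoxy-5-[(6-methoxy-1-oxo-3-pentyl-1H-isochromen-8-yl)oxy]-6'-methyl-6-nitrospiro[isochromane-3,2'-oxan]-1-one | CCCCCC1=Cc2cc(OC)cc(Oc3c([N+](=O)[O-])cc(OC)c4c3C[C@]3(CCC[C@@H](C)O3)OC4=O)c2C(=O)O1
F6 | step 9 | (3S,6'R)-6-amino-8-methoxy-5-[(6-methoxy-1-oxo-3-pentyl-1H-isochromen-8-yl)oxy]-6'-methylspiro[isochromane-3,2'-oxan]-1-one | CCCCCC1=Cc2cc(OC)cc(Oc3c(N)cc(OC)c4c3C[C@]3(CCC[C@@H](C)O3)OC4=O)c2C(=O)O1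
F7 | step 9 | (3S,6'R)-8-methoxy-5-[(6-methoxy-1-oxo-3-pentyl-1H-isochromen-8-yl)oxy]-6'-methyl-1-oxospiro[isochromane-3,2'-oxane]-6-diazonium bromide | CCCCCC1=Cc2cc(OC)cc(Oc3c([N+]#N)cc(OC)c4c3C[C@]3(CCC[C@@H](C)O3)OC4=O)c2C(=O)O1.[Br-]
F8 | step 4 | methyl 2,4-dimethoxy-6-methylbenzoate | COC(=O)c1c(C)cc(OC)cc1OC
F9 | step 4 | methyl 2,4-dimethoxy-6-(2-oxoheptyl)benzoate | CCCCCC(=O)Cc1cc(OC)cc(OC)c1C(=O)OC
F10 | step 4 | 6,8-dimethoxy-3-pentyl-1H-isochromen-1-one | CCCCCC1=Cc2cc(OC)cc(OC)c2C(=O)O1
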